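Central-ring numbering used throughout: C1 carries indole A (6-methoxy-1H-indol-3-yl), C2 and C3 carry methoxy, C4 carries indole B (5-hydroxy-1H-indol-3-yl), C5 and C6 carry methoxy.

## The problem

The target is a hexasubstituted benzene with two indol-3-yl groups para to each other (C1, C4) and methoxy groups on the other four carbons. It has no stereocentre and the two aryl–indole axes carry no descriptor, so the task is purely one of connectivity. The core is symmetric but the two indoles are not (6-methoxy against 5-hydroxy), so the two C(aryl)–C3(indole) bonds must be made in separate, site-defined events on a core that offers no handle for telling its two halves apart. Each of these bonds lies between two ortho-methoxy groups on a very electron-rich ring and next to C2–H and C4–H of the indole, which is an unfavourable setting for oxidative addition and reductive elimination. One phenol (C5–OH of indole B) sits among five aryl methyl ethers and cannot be freed by selective demethylation, so it must travel as a benzyl ether from the start. The free 3-arylindoles (acid-sensitive at C2), the 5-hydroxyindole (air-sensitive) and the tetramethoxyarene (oxidisable to a quinone) call for a neutral, reductive finish.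

The feature that makes the key step possible: C6–C1–C2–C3 carry O, indole A, O, O, the pattern of squaric acid with one oxygen replaced by C3 of indole A. C4–C5 carry indole B and O, the pattern of an enol ether. With no C–H on the ring, all six ring atoms can arrive with their substituents in a cyclobutenone-to-arene ring expansion.

## Retrosynthesis

**19 ⇒ 18 ⇒ 17.** The O–CH2Ph bond and the two N–CO2tBu bonds are cut. The benzyl ether distinguishes the phenol from the methyl ethers from the first step on. The carbamates make both indoles inert to base, electrophiles and organolithium chemistry; they are removed first (17 to 18), so that the air-sensitive hydroxyindole appears only in the last, neutral hydrogenolysis. The forward steps must leave aryl methyl ethers alone.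

**17 ⇒ 16.** The C6–O–CH3 bond is cut. Of the four central methoxy groups only this one is made by alkylation; removing it uncovers the phenol that a ketene-derived ring carbon must carry. The forward step is O-methylation of one hindered phenol while both nitrogens are blocked.

**16 ⇒ 13 (key).** The ring bond C5–C6 is cut and C6 is re-bonded to C3, which folds the arene back to cyclobutenone 13: C6, C1, C2, C3 form the four-membered ring and C4=C5 hangs from C3 as an enol ether. Against cutting the aryl–indole bonds, this removes the hexasubstituted ring altogether. 13 is an isomer of 16 made from two halves that each carry one indole, so the para relation of the indoles is a matter of connectivity and not of selectivity on a symmetric core. The forward reaction must open the four-membered ring with the alkenyl arm turned toward the ketene, close the six-membered ring and tautomerise.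

**13 ⇒ 5 + 10.** The C3–C4 bond and the C3–O–CH3 bond are cut. Cyclobutenedione 5 has two different carbonyls; addition to the one next to the methoxy-bearing carbon places C4 (indole B) para to C1 (indole A). The forward step needs a β-methoxyvinyl anion (formed through dibromide 9 and vinyllithium 11) that lives long enough to add, regioselective 1,2-addition to give alkoxide 12, and O-methylation of that alkoxide.

**5 ⇒ 4 ⇒ 1 + 2.** The C1–C3(indole A) bond is cut as an electrophilic substitution of the unfunctionalised indole 1 by squaric acid dichloride 2 (through chloride 3). Reagent 2 delivers C6, C1, C2, C3 with their oxygens; its second chloride becomes the C2 methoxyl. Monosubstitution at indole C3 is required.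

**10 ⇒ 8 ⇒ 7 ⇒ 6.** C4 is the formyl carbon of commercial aldehyde 6 and C5 with its methoxyl comes from a methoxymethylene ylide. The C4–Br bond is made by bromination–dehydrobromination of enol ether 8. All three steps are standard.

## Roads not taken

**Alternative 1:** Cut both C(aryl)–C3(indole) bonds for two successive Suzuki–Miyaura couplings (Pd(OAc)2, a biaryl phosphine, K3PO4). The electrophile is 1,4-dibromo-2,3,5,6-tetramethoxybenzene A1. It is coupled first with tert-butyl 6-methoxy-3-(pinacolboryl)indole-1-carboxylate A2 to give monobromide A3, then with tert-butyl 5-(benzyloxy)-3-(pinacolboryl)indole-1-carboxylate A4. This is the most obvious route.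
- The two C–Br bonds of A1 are identical, so monocoupling is statistical.
- Each C–Br bond is flanked by two methoxy groups on an electron-rich ring, so oxidative addition and reductive elimination are slow, and the second coupling (on A3) is worse than the first.
- Indol-3-ylboronates protodeboronate readily under the forcing basic conditions this would need.
- Four prefunctionalised partners are required, so it is not shorter, and nothing in the structure is exploited.

**Alternative 2:** Cut the pyrrole rings (N1–C2 and C3–C3a of both indoles) for a double Larock heteroannulation (Pd(OAc)2, base). 1,4-Bis[(trimethylsilyl)ethynyl]-2,3,5,6-tetramethoxybenzene A5 would react with two different ortho-iodoanilines to give the bis(2-silylindole) A6, followed by protodesilylation.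
- The two alkynes of A5 are identical, so installing two different indoles is again statistical unless the alkynes are introduced and unmasked one at a time.
- Alkyne insertion next to a 2,6-dimethoxyaryl group is hindered.
- Regiochemistry rests only on silyl being larger than aryl, and two desilylations are added.
- The chosen plan uses both indoles as bought and never asks a symmetric intermediate to react once.

**Alternative 3:** Cut C1–C6 and C3–C4 along the biosynthetic line, a head-to-tail double Claisen condensation of methyl 3-(6-methoxy-1H-indol-3-yl)-2-oxopropanoate A7 with methyl 3-[5-(benzyloxy)-1H-indol-3-yl]-2-oxopropanoate A8. This would give the bis-indolyl dihydroxyquinone A9, to be reduced and O-methylated four times.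
- A7 and A8 play identical roles, so hetero- against homo-dimerisation is statistical (three quinones).
- Without an enzyme, an enolised arylpyruvate should add to the more electrophilic ketone (aldol) and not to the ester (Claisen).
- Four O-methylations would have to spare two free N–H groups.
- The chosen plan keeps the idea of building the ring but gives each indole a different role (electrophilic dione, nucleophilic vinyl anion), so only the cross-combination can form.

Key step: step 7

Assumption: 1, 2 and 6 are taken as commercial (2 is otherwise one step from squaric acid with oxalyl chloride and catalytic DMF); the target is achiral and its two aryl–indole axes are treated as freely rotating.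

## Route

Step 1
Reactants: 1 6-methoxy-1H-indole; 2 3,4-dichlorocyclobut-3-ene-1,2-dione (squaric acid dichloride)
Product: 4 3-methoxy-4-(6-methoxy-1H-indol-3-yl)cyclobut-3-ene-1,2-dione, via chlorosquaryl indole 3 (not isolated)
Conditions: 2 (1.1 equiv), Et2O, 0 °C to rt; then MeOH, rt to 50 °C
Reagents that add atoms: methanol, CO
Why: Uncatalysed Friedel–Crafts-type chlorosquarylation: indole C3 adds to the vinylogous acid chloride 2 and loses HCl, and the indolyl donor deactivates the remaining C–Cl bond against a second indole. Methanol then replaces that chloride by addition–elimination.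

Step 2
Reactants: 4 3-methoxy-4-(6-methoxy-1H-indol-3-yl)cyclobut-3-ene-1,2-dione
Product: 5 tert-butyl 6-methoxy-3-(2-methoxy-3,4-dioxocyclobut-1-en-1-yl)-1H-indole-1-carboxylate
Conditions: Boc2O, DMAP (cat.), MeCN, rt
Reagents that add atoms: di-tert-butyl dicarbonate, CC(C)(C)OC(=O)OC(=O)OC(C)(C)C
Why: DMAP-catalysed N-acylation of the acidic vinylogous-amide N–H. The carbamate also pulls the nitrogen lone pair away from the dione, so the carbonyl next to the methoxy-bearing carbon stays the more electrophilic one for step 6.

Step 3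
Reactants: 6 5-(benzyloxy)-1H-indole-3-carbaldehyde
Product: 7 tert-butyl 5-(benzyloxy)-3-formyl-1H-indole-1-carboxylate
Conditions: Boc2O, DMAP (cat.), CH2Cl2, rt
Reagents that add atoms: di-tert-butyl dicarbonate, CC(C)(C)OC(=O)OC(=O)OC(C)(C)C
Why: The same DMAP-catalysed N-Boc protection; it tames the indole nucleus for the ylide, bromine and organolithium steps that follow.

Step 4
Reactants: 7 tert-butyl 5-(benzyloxy)-3-formyl-1H-indole-1-carboxylate
Product: 8 tert-butyl 5-(benzyloxy)-3-(2-methoxyethenyl)-1H-indole-1-carboxylate (E/Z mixture)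
Conditions: Ph3P(CH2OMe)Cl, NaN(SiMe3)2, THF, 0 °C; then 7, −78 °C to rt
Reagents that add atoms: (methoxymethyl)triphenylphosphonium chloride, COC[P+](c1ccccc1)(c1ccccc1)c1ccccc1.[Cl-]
Why: Wittig olefination with the non-stabilised methoxymethylene ylide, pre-formed with a non-nucleophilic amide base so that the activated N-Boc group is not cleaved. The alkene geometry does not matter because step 5 erases it.

Step 5
Reactants: 8 tert-butyl 5-(benzyloxy)-3-(2-methoxyethenyl)-1H-indole-1-carboxylate (E/Z mixture)
Product: 10 tert-butyl 5-(benzyloxy)-3-[(Z)-1-bromo-2-methoxyethenyl]-1H-indole-1-carboxylate, via dibromo ether 9 (not isolated)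
Conditions: Br2 (1.0 equiv), CH2Cl2, −78 °C; then i-Pr2NEt, −78 °C to rt; chromatography
Reagents that add atoms: bromine, BrBr
Why: Bromination–dehydrobromination of an enol ether: bromine adds to the enol ether, which is far more nucleophilic than the N-acylated indole nucleus, and the α-bromo ether 9 ionises to an oxocarbenium ion that the amine deprotonates at the bromine-bearing carbon. By analogy with simple 2-bromovinyl ethers the isomer with bromine and methoxy cis should predominate; it is the one carried on.

Step 6
Reactants: 10 tert-butyl 5-(benzyloxy)-3-[(Z)-1-bromo-2-methoxyethenyl]-1H-indole-1-carboxylate; 5 tert-butyl 6-methoxy-3-(2-methoxy-3,4-dioxocyclobut-1-en-1-yl)-1H-indole-1-carboxylate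
Product: 13 tert-butyl 5-(benzyloxy)-3-[(Z)-1-{3-[1-(tert-butoxycarbonyl)-6-methoxy-1H-indol-3-yl]-1,2-dimethoxy-4-oxocyclobut-2-en-1-yl}-2-methoxyethenyl]-1H-indole-1-carboxylate (racemic), via vinyllithium 11 (not isolated), via lithium alkoxide 12 (not isolated)
Conditions: t-BuLi (2.0 equiv), Et2O/THF, −78 °C, 10 min; then 5, THF, −78 °C; then MeOTf, −78 to 0 °C
Reagents that add atoms: methyl trifluoromethanesulfonate, COS(=O)(=O)C(F)(F)F
Why: Bromine–lithium exchange with retention gives β-methoxyvinyllithium 11, held against loss of LiOMe by the cis O–Li contact, as in (Z)-2-ethoxyvinyllithium. 1,2-Addition goes to the carbonyl next to the methoxy-bearing carbon, because the other carbonyl is a vinylogous ester and is shielded by the indole; MeOTf then O-methylates alkoxide 12. The new stereocentre is formed racemic and is destroyed in step 7.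

Step 7
Reactants: 13 tert-butyl 5-(benzyloxy)-3-[(Z)-1-{3-[1-(tert-butoxycarbonyl)-6-methoxy-1H-indol-3-yl]-1,2-dimethoxy-4-oxocyclobut-2-en-1-yl}-2-methoxyethenyl]-1H-indole-1-carboxylate (racemic)
Product: 16 tert-butyl 5-(benzyloxy)-3-{4-[1-(tert-butoxycarbonyl)-6-methoxy-1H-indol-3-yl]-3-hydroxy-2,5,6-trimethoxyphenyl}-1H-indole-1-carboxylate, via dienylketene 14 (not isolated), via cyclohexadienone 15 (not isolated)
Conditions: toluene (degassed, 0.01 M), 110 °C, argon
Reagents that add atoms: none
Why: Heating opens the cyclobutenone by 4π-electrocyclic cleavage of the bond between the carbonyl carbon and the quaternary carbon; the methoxy group on that carbon, the better donor, rotates outward (torquoselectivity), which turns the alkenyl arm inward and gives dienylketene 14 with the ketene carbon and the vinyl terminus on the same side. 14 closes the only new ring, the central six-membered carbocycle, by thermal disrotatory 6π-electrocyclisation between the ketene carbon and the methoxy-bearing vinyl carbon, and dienone 15 aromatises at once by enolisation of its single C–H. The closest known reaction type is the thermal ring expansion of squarate-derived 4-alkenyl-4-alkoxy (or 4-hydroxy) cyclobutenones to hydroquinone derivatives, the intramolecular relative of the Danheiser benzannulation. No stereocentre is created: the racemic centres of 13 and 15 vanish on aromatisation and both faces of the terminus lead to the same arene. Regiochemistry is not decided here but inherited, since each ring carbon arrives with its substituent and the para relation of the indoles follows from the site of addition in step 6. The step itself needs outward rotation of the alkoxy group, secured by its donor character, and closure faster than ketene side reactions, secured because the s-cis triene is the only π-partner in reach (the indole C2=C3 bonds could only give four- or seven-membered rings). The O-methyl ether blocks the two escape routes of the free alcohol, lactonisation of the ketene to a furanone and loss of methanol from the dienone. The methoxy group on the vinyl terminus points inward and slows the closure, hence dilute, degassed toluene at reflux.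

Step 8
Reactants: 16 tert-butyl 5-(benzyloxy)-3-{4-[1-(tert-butoxycarbonyl)-6-methoxy-1H-indol-3-yl]-3-hydroxy-2,5,6-trimethoxyphenyl}-1H-indole-1-carboxylate
Product: 17 tert-butyl 5-(benzyloxy)-3-{4-[1-(tert-butoxycarbonyl)-6-methoxy-1H-indol-3-yl]-2,3,5,6-tetramethoxyphenyl}-1H-indole-1-carboxylate
Conditions: MeI, K2CO3, DMF, rt, argon
Reagents that add atoms: iodomethane, CI
Why: Williamson O-methylation of the single, moderately hindered phenol; both indole nitrogens are still carbamates, so N-methylation cannot compete.

Step 9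
Reactants: 17 tert-butyl 5-(benzyloxy)-3-{4-[1-(tert-butoxycarbonyl)-6-methoxy-1H-indol-3-yl]-2,3,5,6-tetramethoxyphenyl}-1H-indole-1-carboxylate
Product: 18 5-(benzyloxy)-3-[2,3,5,6-tetramethoxy-4-(6-methoxy-1H-indol-3-yl)phenyl]-1H-indole
Conditions: NaOMe (cat.), MeOH/THF, 40 °C
Reagents that add atoms: none
Why: Methoxide-catalysed methanolysis of the two N-acylindole-type carbamates (indolide is a good leaving group); benzyl and methyl ethers are untouched.

Step 10
Reactants: 18 5-(benzyloxy)-3-[2,3,5,6-tetramethoxy-4-(6-methoxy-1H-indol-3-yl)phenyl]-1H-indole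
Product: 19 3-[2,3,5,6-tetramethoxy-4-(6-methoxy-1H-indol-3-yl)phenyl]-1H-indol-5-ol (target)
Conditions: H2 (1 atm), palladium on carbon (Pd/C), EtOAc/MeOH, rt; work-up under argon
Reagents that add atoms: none
Why: Hydrogenolysis of the benzyl ether under neutral conditions, placed last because the free 5-hydroxyindole is air-sensitive; indoles and aryl methyl ethers are inert.

## Compound list

1 | 6-methoxy-1H-indole | COc1ccc2cc[nH]c2c1 | starting material
2 | 3,4-dichlorocyclobut-3-ene-1,2-dione | O=C1C(=O)C(Cl)=C1Cl | starting material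
3 | 3-chloro-4-(6-methoxy-1H-indol-3-yl)cyclobut-3-ene-1,2-dione | COc1ccc2c(C3=C(Cl)C(=O)C3=O)c[nH]c2c1 | intermediate
4 | 3-methoxy-4-(6-methoxy-1H-indol-3-yl)cyclobut-3-ene-1,2-dione | COc1ccc2c(C3=C(OC)C(=O)C3=O)c[nH]c2c1 | intermediate
5 | tert-butyl 6-methoxy-3-(2-methoxy-3,4-dioxocyclobut-1-en-1-yl)-1H-indole-1-carboxylate | COc1ccc2c(C3=C(OC)C(=O)C3=O)cn(C(=O)OC(C)(C)C)c2c1 | intermediate
6 | 5-(benzyloxy)-1H-indole-3-carbaldehyde | O=Cc1c[nH]c2ccc(OCc3ccccc3)cc12 | starting material
7 | tert-butyl 5-(benzyloxy)-3-formyl-1H-indole-1-carboxylate | O=Cc1cn(C(=O)OC(C)(C)C)c2ccc(OCc3ccccc3)cc12 | intermediate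
8 | tert-butyl 5-(benzyloxy)-3-(2-methoxyethenyl)-1H-indole-1-carboxylate (E/Z mixture) | COC=Cc1cn(C(=O)OC(C)(C)C)c2ccc(OCc3ccccc3)cc12 | intermediate
9 | tert-butyl 5-(benzyloxy)-3-(1,2-dibromo-2-methoxyethyl)-1H-indole-1-carboxylate (diastereomer mixture) | COC(Br)C(Br)c1cn(C(=O)OC(C)(C)C)c2ccc(OCc3ccccc3)cc12 | intermediate
10 | tert-butyl 5-(benzyloxy)-3-[(Z)-1-bromo-2-methoxyethenyl]-1H-indole-1-carboxylate | CO/C=C(\Br)c1cn(C(=O)OC(C)(C)C)c2ccc(OCc3ccccc3)cc12 | intermediate
11 | tert-butyl 5-(benzyloxy)-3-(1-lithio-2-methoxyethenyl)-1H-indole-1-carboxylate (Li cis to OMe) | CO/C=C(\[Li])c1cn(C(=O)OC(C)(C)C)c2ccc(OCc3ccccc3)cc12 | intermediate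
12 | lithium alkoxide of the 1-hydroxy analogue of 13 (racemic) | [Li]OC1(/C(=C\OC)c2cn(C(=O)OC(C)(C)C)c3ccc(OCc4ccccc4)cc23)C(OC)=C(c2cn(C(=O)OC(C)(C)C)c3cc(OC)ccc23)C1=O | intermediate
13 | tert-butyl 5-(benzyloxy)-3-[(Z)-1-{3-[1-(tert-butoxycarbonyl)-6-methoxy-1H-indol-3-yl]-1,2-dimethoxy-4-oxocyclobut-2-en-1-yl}-2-methoxyethenyl]-1H-indole-1-carboxylate (racemic) | COC1(/C(=C\OC)c2cn(C(=O)OC(C)(C)C)c3ccc(OCc4ccccc4)cc23)C(OC)=C(c2cn(C(=O)OC(C)(C)C)c3cc(OC)ccc23)C1=O | intermediate
14 | dienylketene from ring opening of 13 (ketene carbon and alkenyl arm cis) | O=C=C(c1cn(C(=O)OC(C)(C)C)c2cc(OC)ccc12)/C(OC)=C(OC)\C(c1cn(C(=O)OC(C)(C)C)c2ccc(OCc3ccccc3)cc12)=C/OC | intermediate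
15 | 6-methoxycyclohexa-2,4-dienone from 6π closure of 14 (racemic) | COC1C(=O)C(c2cn(C(=O)OC(C)(C)C)c3cc(OC)ccc23)=C(OC)C(OC)=C1c1cn(C(=O)OC(C)(C)C)c2ccc(OCc3ccccc3)cc12 | intermediate
16 | tert-butyl 5-(benzyloxy)-3-{4-[1-(tert-butoxycarbonyl)-6-methoxy-1H-indol-3-yl]-3-hydroxy-2,5,6-trimethoxyphenyl}-1H-indole-1-carboxylate | COc1c(O)c(-c2cn(C(=O)OC(C)(C)C)c3cc(OC)ccc23)c(OC)c(OC)c1-c1cn(C(=O)OC(C)(C)C)c2ccc(OCc3ccccc3)cc12 | intermediate
17 | tert-butyl 5-(benzyloxy)-3-{4-[1-(tert-butoxycarbonyl)-6-methoxy-1H-indol-3-yl]-2,3,5,6-tetramethoxyphenyl}-1H-indole-1-carboxylate | COc1ccc2c(-c3c(OC)c(OC)c(-c4cn(C(=O)OC(C)(C)C)c5ccc(OCc6ccccc6)cc45)c(OC)c3OC)cn(C(=O)OC(C)(C)C)c2c1 | intermediate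
18 | 5-(benzyloxy)-3-[2,3,5,6-tetramethoxy-4-(6-methoxy-1H-indol-3-yl)phenyl]-1H-indole | COc1ccc2c(-c3c(OC)c(OC)c(-c4c[nH]c5ccc(OCc6ccccc6)cc45)c(OC)c3OC)c[nH]c2c1 | intermediate
19 | 3-[2,3,5,6-tetramethoxy-4-(6-methoxy-1H-indol-3-yl)phenyl]-1H-indol-5-ol | COc1ccc2c(-c3c(OC)c(OC)c(-c4c[nH]c5ccc(O)cc45)c(OC)c3OC)c[nH]c2c1 | target

## Step count and risks

Total step count: 10. Longest linear sequence: 8 steps (steps 3 to 10, from 6); the other branch (steps 1 and 2) joins at step 6.

**Step 7 (key).** The most likely failure is a sluggish 6π closure: the methoxy group on the vinyl terminus points inward and both reacting ends are flanked by an indole. A long-lived ketene can then dimerise or be captured by adventitious nucleophiles, the carbamates can be lost on prolonged heating, and the electron-rich para-methoxyphenol can be oxidised by air.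
Fallback (sets out from 1, comes back at 18): the central ring is bought instead of built. Acid-promoted conjugate addition of 1 to 2,5-dichloro-1,4-benzoquinone (AcOH, THF) with DDQ reoxidation should give 2,5-dichloro-3-(6-methoxy-1H-indol-3-yl)cyclohexa-2,5-diene-1,4-dione F1. A second addition and reoxidation with commercial 5-(benzyloxy)-1H-indole at the only remaining C–H gives 2-[5-(benzyloxy)-1H-indol-3-yl]-3,6-dichloro-5-(6-methoxy-1H-indol-3-yl)cyclohexa-2,5-diene-1,4-dione F2. NaOMe in MeOH exchanges both vinylogous acid chlorides to give 2-[5-(benzyloxy)-1H-indol-3-yl]-3,6-dimethoxy-5-(6-methoxy-1H-indol-3-yl)cyclohexa-2,5-diene-1,4-dione F3. Reduction with Na2S2O4 to 2-[5-(benzyloxy)-1H-indol-3-yl]-3,6-dimethoxy-5-(6-methoxy-1H-indol-3-yl)benzene-1,4-diol F4 and O-methylation in the same flask (Me2SO4, K2CO3, acetone, argon; carbonate does not deprotonate indole N–H) gives 18, and step 10 follows.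

**Step 6.** The most likely failure is incomplete or unclean capture of the hindered, aggregated lithium alkoxide 12 by MeOTf. Before that, 11 can be eroded by loss of LiOMe if the cis O–Li geometry is not held. Addition at the wrong carbonyl would place the indoles meta, so the regiochemistry of 13 must be confirmed.
Fallback (sets out from 12, comes back at 17): 12 is quenched at −78 °C with aqueous NH4Cl instead of MeOTf to give tert-butyl 5-(benzyloxy)-3-[(Z)-1-{3-[1-(tert-butoxycarbonyl)-6-methoxy-1H-indol-3-yl]-1-hydroxy-2-methoxy-4-oxocyclobut-2-en-1-yl}-2-methoxyethenyl]-1H-indole-1-carboxylate F5. Heating in toluene, the classical hydroxy version of the ring expansion, gives tert-butyl 5-(benzyloxy)-3-{4-[1-(tert-butoxycarbonyl)-6-methoxy-1H-indol-3-yl]-3,6-dihydroxy-2,5-dimethoxyphenyl}-1H-indole-1-carboxylate F6. Double O-methylation (MeI, K2CO3, DMF) reaches 17.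

**Step 5.** The most likely failure is competing electrophilic bromination of the benzyloxy-substituted indole nucleus and decomposition of the readily ionised dibromide 9 before elimination, together with poor control of alkene geometry.
Fallback (sets out from 8, comes back at 10): NBS in MeOH/CH2Cl2 with NaHCO3 at −40 °C captures the intermediate cation as the isolable acetal tert-butyl 5-(benzyloxy)-3-(1-bromo-2,2-dimethoxyethyl)-1H-indole-1-carboxylate F7. TMSOTf and i-Pr2NEt then eliminate methanol (acetal to enol ether) to give 10.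

**Step 1.** The most likely failure is over-reaction to the bis-indolyl dione or acid-induced oligomerisation of the electron-rich indole by the HCl set free.
Fallback (sets out from 1, comes back at 5): C3 iodination (I2, KOH, DMF) and N-Boc protection in the same flask (Boc2O, DMAP) give tert-butyl 3-iodo-6-methoxy-1H-indole-1-carboxylate F8. Iodine–magnesium exchange (i-PrMgCl·LiCl, THF, −40 °C) and addition to commercial 3,4-dimethoxycyclobut-3-ene-1,2-dione at −78 °C give tert-butyl 3-(1-hydroxy-2,3-dimethoxy-4-oxocyclobut-2-en-1-yl)-6-methoxy-1H-indole-1-carboxylate F9. Trifluoroacetic anhydride, then water, rearranges F9 with loss of methanol to 5.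

## Further compounds

F1 | step 7 | 2,5-dichloro-3-(6-methoxy-1H-indol-3-yl)cyclohexa-2,5-diene-1,4-dione | COc1ccc2c(C3=C(Cl)C(=O)C=C(Cl)C3=O)c[nH]c2c1
F2 | step 7 | 2-[5-(benzyloxy)-1H-indol-3-yl]-3,6-dichloro-5-(6-methoxy-1H-indol-3-yl)cyclohexa-2,5-diene-1,4-dione | COc1ccc2c(C3=C(Cl)C(=O)C(c4c[nH]c5ccc(OCc6ccccc6)cc45)=C(Cl)C3=O)c[nH]c2c1
F3 | step 7 | 2-[5-(benzyloxy)-1H-indol-3-yl]-3,6-dimethoxy-5-(6-methoxy-1H-indol-3-yl)cyclohexa-2,5-diene-1,4-dione | COc1ccc2c(C3=C(OC)C(=O)C(c4c[nH]c5ccc(OCc6ccccc6)cc45)=C(OC)C3=O)c[nH]c2c1
F4 | step 7 | 2-[5-(benzyloxy)-1H-indol-3-yl]-3,6-dimethoxy-5-(6-methoxy-1H-indol-3-yl)benzene-1,4-diol | COc1ccc2c(-c3c(OC)c(O)c(-c4c[nH]c5ccc(OCc6ccccc6)cc45)c(OC)c3O)c[nH]c2c1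
F5 | step 6 | tert-butyl 5-(benzyloxy)-3-[(Z)-1-{3-[1-(tert-butoxycarbonyl)-6-methoxy-1H-indol-3-yl]-1-hydroxy-2-methoxy-4-oxocyclobut-2-en-1-yl}-2-methoxyethenyl]-1H-indole-1-carboxylate (racemic) | OC1(/C(=C\OC)c2cn(C(=O)OC(C)(C)C)c3ccc(OCc4ccccc4)cc23)C(OC)=C(c2cn(C(=O)OC(C)(C)C)c3cc(OC)ccc23)C1=O
F6 | step 6 | tert-butyl 5-(benzyloxy)-3-{4-[1-(tert-butoxycarbonyl)-6-methoxy-1H-indol-3-yl]-3,6-dihydroxy-2,5-dimethoxyphenyl}-1H-indole-1-carboxylate | COc1c(O)c(-c2cn(C(=O)OC(C)(C)C)c3cc(OC)ccc23)c(OC)c(O)c1-c1cn(C(=O)OC(C)(C)C)c2ccc(OCc3ccccc3)cc12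
F7 | step 5 | tert-butyl 5-(benzyloxy)-3-(1-bromo-2,2-dimethoxyethyl)-1H-indole-1-carboxylate (racemic) | COC(OC)C(Br)c1cn(C(=O)OC(C)(C)C)c2ccc(OCc3ccccc3)cc12
F8 | step 1 | tert-butyl 3-iodo-6-methoxy-1H-indole-1-carboxylate | COc1ccc2c(I)cn(C(=O)OC(C)(C)C)c2c1
F9 | step 1 | tert-butyl 3-(1-hydroxy-2,3-dimethoxy-4-oxocyclobut-2-en-1-yl)-6-methoxy-1H-indole-1-carboxylate (racemic) | COC1=C(OC)C(O)(c2cn(C(=O)OC(C)(C)C)c3cc(OC)ccc23)C1=O
A1 | alternative 1 | 1,4-dibromo-2,3,5,6-tetramethoxybenzene | COc1c(Br)c(OC)c(OC)c(Br)c1OC
A2 | alternative 1 | tert-butyl 6-methoxy-3-(4,4,5,5-tetramethyl-1,3,2-dioxaborolan-2-yl)-1H-indole-1-carboxylate | COc1ccc2c(B3OC(C)(C)C(C)(C)O3)cn(C(=O)OC(C)(C)C)c2c1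
A3 | alternative 1 | tert-butyl 3-(4-bromo-2,3,5,6-tetramethoxyphenyl)-6-methoxy-1H-indole-1-carboxylate | COc1ccc2c(-c3c(OC)c(OC)c(Br)c(OC)c3OC)cn(C(=O)OC(C)(C)C)c2c1
A4 | alternative 1 | tert-butyl 5-(benzyloxy)-3-(4,4,5,5-tetramethyl-1,3,2-dioxaborolan-2-yl)-1H-indole-1-carboxylate | CC1(C)OB(c2cn(C(=O)OC(C)(C)C)c3ccc(OCc4ccccc4)cc23)OC1(C)C
A5 | alternative 2 | 1,4-bis[(trimethylsilyl)ethynyl]-2,3,5,6-tetramethoxybenzene | COc1c(C#C[Si](C)(C)C)c(OC)c(OC)c(C#C[Si](C)(C)C)c1OC
A6 | alternative 2 | 5-(benzyloxy)-3-{2,3,5,6-tetramethoxy-4-[6-methoxy-2-(trimethylsilyl)-1H-indol-3-yl]phenyl}-2-(trimethylsilyl)-1H-indole | COc1ccc2c(-c3c(OC)c(OC)c(-c4c([Si](C)(C)C)[nH]c5ccc(OCc6ccccc6)cc45)c(OC)c3OC)c([Si](C)(C)C)[nH]c2c1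
A7 | alternative 3 | methyl 3-(6-methoxy-1H-indol-3-yl)-2-oxopropanoate | COC(=O)C(=O)Cc1c[nH]c2cc(OC)ccc12
A8 | alternative 3 | methyl 3-[5-(benzyloxy)-1H-indol-3-yl]-2-oxopropanoate | COC(=O)C(=O)Cc1c[nH]c2ccc(OCc3ccccc3)cc12
A9 | alternative 3 | 2-[5-(benzyloxy)-1H-indol-3-yl]-3,6-dihydroxy-5-(6-methoxy-1H-indol-3-yl)cyclohexa-2,5-diene-1,4-dione | COc1ccc2c(C3=C(O)C(=O)C(c4c[nH]c5ccc(OCc6ccccc6)cc45)=C(O)C3=O)c[nH]c2c1
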